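# Proposed synthesis of (−)-(7R,8S,7'E)-3,4,5,5'-tetramethoxy-4',7-epoxy-8,3'-neolign-7'-ene-9,9'-diol (12) by asymmetric Prins hydroxymethylation of a stilbene

## The problem

The target 12 is an 8,3'-neolignan built on a 2,3-dihydrobenzofuran. Ring A is tied to the side chain twice, through the C3'–C8 carbon–carbon bond and the O4'–C7 ether bond; C7 carries ring B (3,4,5-trimethoxyphenyl), C8 carries the hydroxymethyl carbon C9, and ring A also holds a methoxy group at C5' and the (E)-allylic alcohol chain C7'–C9' at C1'. The only stereocentres are the neighbours C7 and C8, trans to each other and (7R,8S). They are unequal tasks. C7 is a benzylic ether carbon beside an aryl ring with a para-methoxy group, so it can be formed or corrected through its cation, and C8 then dictates it because the trans ring is the stable one. C8 is an all-carbon centre that cannot be equilibrated and that nothing else in the molecule controls, so its absolute configuration must come from a reagent or catalyst. The same ease of ionisation makes the molecule delicate: acid can reopen the C7–O4' bond, a long-lived C7 cation can expel C9 as formaldehyde or lose H8, and the para-alkoxycinnamyl alcohol at C1' ionises and oxidises readily, so it should be made last, after all acid chemistry. Ring B is electron-rich and open to electrophiles at its two free positions. The feature that allows a short route is the array O–C7–C8–C9–O: C8 bears a one-carbon oxygenated branch and lies beside C7, which bears oxygen and adjoins ring B. This is the pattern left when a C7=C8 stilbene adds formaldehyde in a Prins reaction, and the phenol oxygen O4', ortho to C3' on ring A, is placed to take over C7 from the acetal oxygen afterwards.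

## Retrosynthesis

**12 ⇒ 11 (C9' oxidation level).** No skeletal bond is cut: the allylic alcohol is traced back to the methyl (E)-enoate 11. This keeps the acid-labile cinnamyl alcohol out of every acid step, and the enoate serves as an inert, electron-withdrawing spectator on ring A until then. The forward step only has to be a clean 1,2-reduction of a conjugated ester in the presence of a benzylic aryl ether.

**11 ⇒ 8 (O4'–C7, through 10 and 9).** The ring ether bond O4'–C7 is cut, C7–O and C9–O are tied together through a formaldehyde acetal, and the phenol is acetylated, giving the trans-4,5-disubstituted 1,3-dioxane 8. Of the ring bonds of 11, this is the only one that can form under thermodynamic control: the cation at C7 is captured by O4' with the trans outcome fixed by C8. Cutting C3'–C8 or C7–C8 instead would require a new stereo-inducing event at C8. Compound 8 is no smaller than 11, but its two stereocentres now sit in a ring that one intermolecular reaction can assemble. The forward reaction must remove the acetate, exchange the acetal (via phenol 9 and triol 10), ionise C7 and close the five-membered ring without disturbing C8.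

**8 ⇒ 6 + 7 (C8–C9 and C7–O, Prins transform).** Removing the two formaldehyde units (7) from the dioxane leaves the (E)-stilbene 6. The neighbouring cuts are an aldol cut at C7–C8 or an arylation cut at C3'–C8. Each needs a stoichiometric chiral controller on an arylacetic acid derivative and several protecting groups. The Prins cut removes both stereocentres at once and leaves an achiral, flat olefin and the cheapest C1 electrophile. The forward reaction must deliver carbon to C8 and oxygen to C7 (regiochemistry), choose one face of C8 (enantioselectivity) and add syn across the (E)-olefin (trans ring). The substituents of 6 are chosen for this. The acetate on O4' and the enoate at C1' make ring A the electron-poor end, so charge develops at C7 beside ring B. The enoate, unlike an aldehyde at C1', cannot act as a competing Prins electrophile, and it already contains C7'–C9'.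

**6 ⇒ 3 + 5 (C3'–C8, Heck transform).** The stilbene is cut between ring A and the olefin, giving aryl iodide 3 and styrene 5. A carbonyl-olefination route to the stilbene would need a benzylic phosphorus reagent at C3' of ring A, which no cheap starting material offers. The iodine of 1 already marks C3'. Both fragments are one-ring compounds. The forward coupling must be (E)-selective and must leave the aryl acetate and the enoate of 3 intact.

**3 ⇒ 2 ⇒ 1 and 5 ⇒ 4.** The enoate of 3 is cut at C7'=C8' (Wittig transform) to aldehyde 2, the acetate of commercial 5-iodovanillin 1. Styrene 5 is cut at its vinyl double bond to commercial aldehyde 4. Both forward reactions are routine olefinations; the stabilised ylide must give the (E)-enoate.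

## Roads not taken

**Alternative 1:** Three-component conjunctive coupling. The cut removes the ring B–C7 and C3'–C8 bonds together, leading to alkenyl boronate A1, aryllithium A2 and ring A bromide A3. Forward, A1 and A2 form a boron ate complex. A palladium catalyst with a chiral ferrocenyl diphosphine of the MandyPhos type adds oxidatively to A3, and the aryl-palladium species induces a 1,2-shift of the trimethoxyphenyl group from boron to C7 while ring A is delivered to C8. The product is the secondary benzylic boronate A4; no ring closes.
- Merits: two skeletal C–C bonds and both stereocentres arise in one catalytic enantioselective step from three simple pieces. In convergence this is better than the chosen plan, whose key step makes one C–C bond on a pre-assembled stilbene.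
- Weak points: A1 is a 1,2-disubstituted alkenyl boronate, a class in which the metallate shift is slow and direct Suzuki-type transfer competes. A3 carries an ortho substituent next to the reacting carbon, and bromide ion tends to inhibit the cationic palladium intermediate.
- Distance from the target: A4 still needs C–B oxidation, removal of the phenol protecting group, ring closure at C7 (the same C7–O event as in the chosen plan), acetal hydrolysis, chain extension, reduction and desilylation. Three protecting groups are carried.
- Comparison: both key steps stretch their precedent. The chosen plan offers in return one protecting group (an acetate that also steers the regiochemistry), no organolithium, the C9 carbon and oxygen supplied by formaldehyde, and a seven-step route.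

**Alternative 2:** Stereoconvergent cation cyclisation onto a preset C8. Only O4'–C7 is cut. Forward, a sulfonic acid in an alcohol solvent removes the phenol protecting group of diol A5 and ionises its benzylic C7 hydroxyl; the freed phenol oxygen traps the cation and gives the trans-dihydrobenzofuran A6.
- Merits: the closure is robust and closely precedented, the configuration at C7 of A5 is irrelevant, and the trans ring results under thermodynamic control.
- Weak points: the key step makes no C–C bond and sets no absolute configuration. C8 must come from an earlier asymmetric step, typically an auxiliary-controlled aldol with stoichiometric chirality, so the real problem is moved upstream. The bromide of A6 must still be extended to the C7'–C9' chain and reduced.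
- Comparison: in reliability this road is better than the chosen plan, since every step has a close analogue. Its ring closure is the same event as step 6 here. The chosen plan offers in return the catalytic creation of C8 and the C8–C9 bond from a flat olefin in one step, no auxiliary to attach and remove, and a shorter sequence.

**Alternative 3:** ortho-Quinone methide and sulfonium ylide [4+1] annulation. C7–C8 and O4'–C7 are cut together. Forward, a carbonate base expels sulfinate from sulfone A7 to release the ortho-quinone methide and deprotonates the chiral benzylic sulfonium salt A8 (written here with a C2-symmetric thiolane as the sulfide). The ylide carbon adds to C8, and the phenoxide displaces the sulfide at C7, closing the trans ring of silyl ether A9.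
- Merits: one step forms a C–C bond, the C–O bond, the heterocycle and both stereocentres. In directness of ring construction this is better than the chosen plan, which needs a second step to move C7 from the acetal oxygen to the phenol.
- Weak points: the quinone methide from A7 has an alkyl-type substituent (the silyloxymethyl group) on its exocyclic carbon. Such species tautomerise to ortho-hydroxystyrenes and dimerise more readily than aryl-substituted ones. The new centre at C8 lies on the quinone methide, one bond removed from the chiral sulfur, so enantiocontrol at C8 rests on an addition that may be reversible. The chirality is stoichiometric (though the sulfide is recoverable). A7 and A8 each need their own preparation, and A9 still needs chain extension, desilylation and reduction.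
- Comparison: the chosen plan offers in return a catalytic source of chirality that acts directly at C8 in the C–C bond-forming event, bench-stable precursors (a stilbene and paraformaldehyde), and fewer protecting groups.

Key step: step 5

Assumption: the sense of induction of the confined acid on a 1,2-diaryl olefin cannot be predicted in advance; the route is written for the catalyst antipode that delivers (4S,5S)-8 (both antipodes come from (R)- or (S)-BINOL, are prepared separately and are not counted as route steps).

## Route

Step 1
Reactants: 1 4-hydroxy-3-iodo-5-methoxybenzaldehyde (5-iodovanillin)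
Product: 2 4-formyl-2-iodo-6-methoxyphenyl acetate
Conditions: Ac2O, pyridine, rt
Reagents that add atoms: acetic anhydride, CC(=O)OC(C)=O
Why: O-acylation of the phenol (nucleophilic acyl substitution with pyridine as base and acyl-transfer agent); the acetate is the electron-withdrawing mask that ring A needs in step 5 and keeps a phenoxide away from the ylide and the palladium catalyst.

Step 2
Reactants: 2 4-formyl-2-iodo-6-methoxyphenyl acetate
Product: 3 methyl (2E)-3-[4-(acetyloxy)-3-iodo-5-methoxyphenyl]prop-2-enoate
Conditions: Ph3P=CHCO2Me, CH2Cl2, rt to 40 °C
Reagents that add atoms: methyl (triphenylphosphoranylidene)acetate, COC(=O)C=P(c1ccccc1)(c1ccccc1)c1ccccc1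
Why: Wittig olefination with a stabilised ylide, which gives the (E)-enoate; the neutral conditions leave the aryl acetate and the iodide untouched, and the aldehyde is converted into the complete C7'–C9' chain before any acid chemistry.

Step 3
Reactants: 4 3,4,5-trimethoxybenzaldehyde
Product: 5 5-ethenyl-1,2,3-trimethoxybenzene (3,4,5-trimethoxystyrene)
Conditions: Ph3PCH3Br, KOtBu, THF, 0 °C to rt
Reagents that add atoms: methyltriphenylphosphonium bromide, C[P+](c1ccccc1)(c1ccccc1)c1ccccc1.[Br-]
Why: Wittig methylenation of an aromatic aldehyde with the non-stabilised ylide made in the flask; no stereochemical issue arises, and the styrene is used promptly to avoid polymerisation.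

Step 4
Reactants: 3 methyl (2E)-3-[4-(acetyloxy)-3-iodo-5-methoxyphenyl]prop-2-enoate, 5 5-ethenyl-1,2,3-trimethoxybenzene
Product: 6 methyl (2E)-3-{4-(acetyloxy)-3-methoxy-5-[(E)-2-(3,4,5-trimethoxyphenyl)ethenyl]phenyl}prop-2-enoate
Conditions: Pd(OAc)2 (5 mol %), P(o-tol)3 (10 mol %), Et3N, DMF, 90 °C
Reagents that add atoms: none
Why: Mizoroki–Heck reaction: the aryl iodide adds oxidatively to zerovalent palladium, the terminal styrene inserts syn at its unsubstituted carbon (C3'–C8), and syn β-hydride elimination gives the (E)-stilbene; the internal, conjugated enoate double bond of 3 inserts far more slowly than the monosubstituted styrene.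

Step 5
Reactants: 6 methyl (2E)-3-{4-(acetyloxy)-3-methoxy-5-[(E)-2-(3,4,5-trimethoxyphenyl)ethenyl]phenyl}prop-2-enoate, 7 formaldehyde (charged as paraformaldehyde; two molecules enter the product)
Product: 8 methyl (2E)-3-{4-(acetyloxy)-3-methoxy-5-[(4S,5S)-4-(3,4,5-trimethoxyphenyl)-1,3-dioxan-5-yl]phenyl}prop-2-enoate
Conditions: (CH2O)n (excess), confined BINOL-derived imino-imidodiphosphate (iIDP) Brønsted acid (5 mol %), CHCl3/cyclohexane, rt
Reagents that add atoms: none
Why: Proposed new method: the confined acid protonates a formaldehyde oligomer inside its chiral pocket, C8 of the stilbene attacks the oxocarbenium carbon (C8–C9) while positive charge builds at C7 beside ring B, and the hydroxymethoxy oxygen of the same formaldehyde dimer closes onto C7 in a concerted but strongly asynchronous syn addition; the closest known reaction type is the confined-acid-catalysed asymmetric intermolecular Prins reaction of terminal styrenes with paraformaldehyde to 4-aryl-1,3-dioxanes, for which an (E)-1,2-diaryl olefin would be a new substrate class. The one ring formed, the 1,3-dioxane, closes by six-membered C7–O bond formation in a chair-like array, formally a (4+2) annulation of the olefin with the C–O–C–O unit of the protonated formaldehyde dimer. C8 is set by the chiral counter-anion, which leaves only one face of the olefin open to the electrophile. C7 follows from the (E) geometry and the syn addition, so both aryl groups end up equatorial and trans, (4S,5S). The step needs regioselectivity, and the substrate supplies it: ring B has a para-methoxy donor, whereas ring A is deactivated by the ortho-acetoxy group and the meta-enoate, so charge goes to C7 and carbon to C8. Chemoselectivity rests on the enoate double bond being too electron-poor to attack the oxocarbenium ion and on formaldehyde being the only aldehyde present. The acetate must stay in place, because a free ortho-hydroxyl would reverse the polarity of the olefin.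

Step 6
Reactants: 8 methyl (2E)-3-{4-(acetyloxy)-3-methoxy-5-[(4S,5S)-4-(3,4,5-trimethoxyphenyl)-1,3-dioxan-5-yl]phenyl}prop-2-enoate
Product: 11 methyl (2E)-3-[(2R,3S)-3-(hydroxymethyl)-7-methoxy-2-(3,4,5-trimethoxyphenyl)-2,3-dihydro-1-benzofuran-5-yl]prop-2-enoate, via free phenol dioxane 9 (not isolated), via benzylic triol 10 (not isolated)
Conditions: HCl (1.25 M in MeOH), 60 °C, CH2(OMe)2 distilled off
Reagents that add atoms: none
Why: Acid-catalysed methanolysis first removes the aryl acetate (9) and then exchanges the formaldehyde acetal to volatile dimethoxymethane (transacetalisation, 10); the benzylic C7 oxygen ionises (SN1, cation stabilised by ring B) and the ortho phenol oxygen O4' captures it in a five-membered closure. C8 is not touched, and the reversible closure places ring B trans to C9, which makes C7 (R); the methyl enoate is inert to methanolic acid.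

Step 7
Reactants: 11 methyl (2E)-3-[(2R,3S)-3-(hydroxymethyl)-7-methoxy-2-(3,4,5-trimethoxyphenyl)-2,3-dihydro-1-benzofuran-5-yl]prop-2-enoate
Product: 12 (2E)-3-[(2R,3S)-3-(hydroxymethyl)-7-methoxy-2-(3,4,5-trimethoxyphenyl)-2,3-dihydro-1-benzofuran-5-yl]prop-2-en-1-ol (the target)
Conditions: i-Bu2AlH (4.5 equiv), CH2Cl2, −78 °C; aq. KNaC4H4O6 (potassium sodium tartrate) work-up
Reagents that add atoms: none
Why: 1,2-Reduction of the α,β-unsaturated methyl ester to the (E)-allylic alcohol by the aluminium hydride at low temperature, with excess reagent to cover the free C9 hydroxyl; the benzylic ether and both stereocentres are untouched, and the non-acidic tartrate work-up protects the acid-labile para-alkoxycinnamyl alcohol.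

## Compound list

1 | 4-hydroxy-3-iodo-5-methoxybenzaldehyde (5-iodovanillin) | COc1cc(C=O)cc(I)c1O | starting material
2 | 4-formyl-2-iodo-6-methoxyphenyl acetate | CC(=O)Oc1c(I)cc(C=O)cc1OC | intermediate
3 | methyl (2E)-3-[4-(acetyloxy)-3-iodo-5-methoxyphenyl]prop-2-enoate | COC(=O)/C=C/c1cc(I)c(OC(C)=O)c(OC)c1 | intermediate
4 | 3,4,5-trimethoxybenzaldehyde | COc1cc(C=O)cc(OC)c1OC | starting material
5 | 5-ethenyl-1,2,3-trimethoxybenzene (3,4,5-trimethoxystyrene) | C=Cc1cc(OC)c(OC)c(OC)c1 | intermediate
6 | methyl (2E)-3-{4-(acetyloxy)-3-methoxy-5-[(E)-2-(3,4,5-trimethoxyphenyl)ethenyl]phenyl}prop-2-enoate | COC(=O)/C=C/c1cc(OC)c(OC(C)=O)c(/C=C/c2cc(OC)c(OC)c(OC)c2)c1 | intermediate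
7 | formaldehyde (used as paraformaldehyde) | C=O | starting material
8 | methyl (2E)-3-{4-(acetyloxy)-3-methoxy-5-[(4S,5S)-4-(3,4,5-trimethoxyphenyl)-1,3-dioxan-5-yl]phenyl}prop-2-enoate | COc1cc([C@H]2OCOC[C@@H]2c3cc(/C=C/C(=O)OC)cc(OC)c3OC(C)=O)cc(OC)c1OC | intermediate
9 | methyl (2E)-3-{4-hydroxy-3-methoxy-5-[(4S,5S)-4-(3,4,5-trimethoxyphenyl)-1,3-dioxan-5-yl]phenyl}prop-2-enoate | COc1cc([C@H]2OCOC[C@@H]2c3cc(/C=C/C(=O)OC)cc(OC)c3O)cc(OC)c1OC | intermediate (not isolated)
10 | methyl (2E)-3-{3-[(1S,2S)-1,3-dihydroxy-1-(3,4,5-trimethoxyphenyl)propan-2-yl]-4-hydroxy-5-methoxyphenyl}prop-2-enoate | COC(=O)/C=C/c1cc(OC)c(O)c(c1)[C@@H](CO)[C@H](O)c1cc(OC)c(OC)c(OC)c1 | intermediate (not isolated)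
11 | methyl (2E)-3-[(2R,3S)-3-(hydroxymethyl)-7-methoxy-2-(3,4,5-trimethoxyphenyl)-2,3-dihydro-1-benzofuran-5-yl]prop-2-enoate | COc1cc([C@@H]2Oc3c(OC)cc(/C=C/C(=O)OC)cc3[C@H]2CO)cc(OC)c1OC | intermediate
12 | (2E)-3-[(2R,3S)-3-(hydroxymethyl)-7-methoxy-2-(3,4,5-trimethoxyphenyl)-2,3-dihydro-1-benzofuran-5-yl]prop-2-en-1-ol | COc1cc([C@@H]2Oc3c(OC)cc(/C=C/CO)cc3[C@H]2CO)cc(OC)c1OC | target

## Step count and risks

Total: 7 steps. Longest linear sequence: 6 steps (1 → 2 → 3 → 6 → 8 → 11 → 12, that is steps 1, 2, 4, 5, 6 and 7); step 3 supplies the second fragment.

**Step 5 (key step, proposed new method).**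
- Most likely failure: insufficient reactivity of the internal, doubly conjugated olefin inside the confined pocket. Any forcing that overcomes this is likely to cost facial selectivity at C8.
- Side processes: electrophilic hydroxymethylation of ring B at its two free positions, and cationic oligomerisation.
- Regiocontrol may erode, because the para-methoxy group of ring B is flanked by two methoxy groups and is only partly conjugated.
- Fallback (known chemistry: a classical strong-acid Prins reaction combined with a covalently bound resolving group; it sets out from 6 and comes back at 9). The acetate is exchanged for a chiral carbonate, so that the acyl protecting group also serves as resolving agent.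
  - K2CO3 (catalytic) in MeOH converts 6 into the free phenol methyl (2E)-3-{4-hydroxy-3-methoxy-5-[(E)-2-(3,4,5-trimethoxyphenyl)ethenyl]phenyl}prop-2-enoate F1.
  - (−)-Menthyl chloroformate and pyridine convert F1 into the aryl menthyl carbonate methyl (2E)-3-{3-methoxy-4-({[(1R,2S,5R)-5-methyl-2-(propan-2-yl)cyclohexyl]oxy}carbonyloxy)-5-[(E)-2-(3,4,5-trimethoxyphenyl)ethenyl]phenyl}prop-2-enoate F2, which has the same electronic bias as 6.
  - F2 is submitted to a Prins reaction with 7 under catalytic TfOH in CH2Cl2 at 0 °C. No induction by the remote menthyl group is counted on. The two trans-dioxanes, the (4S,5S)-dioxanyl menthyl carbonate F3 and the (4R,5R)-dioxanyl menthyl carbonate F4, are diastereomers and should be separable by crystallisation or chromatography.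
  - K2CO3 in MeOH cleaves the carbonate of F3 to phenol 9, which is taken directly into the acid conditions of step 6.

**Step 6.**
- Most likely failure: the C7 cation lives long enough to fragment (loss of C9 as formaldehyde, a retro-Prins process that returns a stilbene) or to lose H8, which would erase the C8 centre.
- Also possible: incomplete exchange of the robust formaldehyde acetal, or capture of C7 by methanol in competition with ring closure.
- Fallback (sets out from 8 and comes back at 11). The acetal is dismantled irreversibly by electrophilic acetolysis, and the ring is closed in a separate, non-nucleophilic medium.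
  - Ac2O with catalytic H2SO4 at 0 °C opens the dioxane of 8 to the triacetate methyl (2E)-3-{4-(acetyloxy)-3-[(1S,2S)-3-(acetyloxy)-1-[(acetyloxy)methoxy]-1-(3,4,5-trimethoxyphenyl)propan-2-yl]-5-methoxyphenyl}prop-2-enoate F5.
  - K2CO3 in MeOH removes the three acetyl groups and the hemiformal, giving triol 10, this time isolated. Any loss of configuration at C7 on the way is of no consequence.
  - A catalytic amount of p-TsOH in CH2Cl2 at 0 °C to rt closes 10 to 11. Capture by the ortho phenol should outrun fragmentation and elimination under these conditions.

**Step 4.**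
- Most likely failure: cleavage of the aryl acetate by the amine base at 90 °C. The resulting phenoxide slows the coupling and gives a mixture of acetylated and free products.
- Fallback (sets out from 3 and comes back at 6). The protecting-group order is changed so that the coupling is run on the free phenol.
  - K2CO3 in MeOH converts 3 into methyl (2E)-3-(4-hydroxy-3-iodo-5-methoxyphenyl)prop-2-enoate F6.
  - The Heck reaction of F6 with 5 (Pd(OAc)2, P(o-tol)3, Et3N, DMF) gives the phenol stilbene methyl (2E)-3-{4-hydroxy-3-methoxy-5-[(E)-2-(3,4,5-trimethoxyphenyl)ethenyl]phenyl}prop-2-enoate F1.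
  - Ac2O in pyridine acetylates F1 to 6.

## Further compounds

F1 | step 5 | methyl (2E)-3-{4-hydroxy-3-methoxy-5-[(E)-2-(3,4,5-trimethoxyphenyl)ethenyl]phenyl}prop-2-enoate | COC(=O)/C=C/c1cc(OC)c(O)c(/C=C/c2cc(OC)c(OC)c(OC)c2)c1
F2 | step 5 | methyl (2E)-3-{3-methoxy-4-({[(1R,2S,5R)-5-methyl-2-(propan-2-yl)cyclohexyl]oxy}carbonyloxy)-5-[(E)-2-(3,4,5-trimethoxyphenyl)ethenyl]phenyl}prop-2-enoate | COC(=O)/C=C/c1cc(OC)c(OC(=O)O[C@@H]2C[C@H](C)CC[C@H]2C(C)C)c(/C=C/c3cc(OC)c(OC)c(OC)c3)c1
F3 | step 5 | methyl (2E)-3-{3-methoxy-4-({[(1R,2S,5R)-5-methyl-2-(propan-2-yl)cyclohexyl]oxy}carbonyloxy)-5-[(4S,5S)-4-(3,4,5-trimethoxyphenyl)-1,3-dioxan-5-yl]phenyl}prop-2-enoate | COc1cc([C@H]2OCOC[C@@H]2c3cc(/C=C/C(=O)OC)cc(OC)c3OC(=O)O[C@@H]4C[C@H](C)CC[C@H]4C(C)C)cc(OC)c1OC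
F4 | step 5 | methyl (2E)-3-{3-methoxy-4-({[(1R,2S,5R)-5-methyl-2-(propan-2-yl)cyclohexyl]oxy}carbonyloxy)-5-[(4R,5R)-4-(3,4,5-trimethoxyphenyl)-1,3-dioxan-5-yl]phenyl}prop-2-enoate | COc1cc([C@@H]2OCOC[C@H]2c3cc(/C=C/C(=O)OC)cc(OC)c3OC(=O)O[C@@H]4C[C@H](C)CC[C@H]4C(C)C)cc(OC)c1OC
F5 | step 6 | methyl (2E)-3-{4-(acetyloxy)-3-[(1S,2S)-3-(acetyloxy)-1-[(acetyloxy)methoxy]-1-(3,4,5-trimethoxyphenyl)propan-2-yl]-5-methoxyphenyl}prop-2-enoate | COC(=O)/C=C/c1cc(OC)c(OC(C)=O)c(c1)[C@@H](COC(C)=O)[C@H](OCOC(C)=O)c1cc(OC)c(OC)c(OC)c1
F6 | step 4 | methyl (2E)-3-(4-hydroxy-3-iodo-5-methoxyphenyl)prop-2-enoate | COC(=O)/C=C/c1cc(I)c(O)c(OC)c1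
A1 | alternative 1 | tert-butyldimethyl{[(2E)-3-(4,4,5,5-tetramethyl-1,3,2-dioxaborolan-2-yl)prop-2-en-1-yl]oxy}silane | CC(C)(C)[Si](C)(C)OC/C=C/B1OC(C)(C)C(C)(C)O1
A2 | alternative 1 | (3,4,5-trimethoxyphenyl)lithium | [Li]c1cc(OC)c(OC)c(OC)c1
A3 | alternative 1 | 1-bromo-5-(dimethoxymethyl)-3-methoxy-2-(methoxymethoxy)benzene | COCOc1c(Br)cc(C(OC)OC)cc1OC
A4 | alternative 1 | tert-butyl{[(2S,3R)-2-[5-(dimethoxymethyl)-3-methoxy-2-(methoxymethoxy)phenyl]-3-(4,4,5,5-tetramethyl-1,3,2-dioxaborolan-2-yl)-3-(3,4,5-trimethoxyphenyl)propyl]oxy}dimethylsilane | COc1cc([C@H](B3OC(C)(C)C(C)(C)O3)[C@H](CO[Si](C)(C)C(C)(C)C)c2cc(C(OC)OC)cc(OC)c2OCOC)cc(OC)c1OC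
A5 | alternative 2 | (2S)-2-[5-bromo-3-methoxy-2-(methoxymethoxy)phenyl]-1-(3,4,5-trimethoxyphenyl)propane-1,3-diol (either configuration at C1) | COCOc1c(OC)cc(Br)cc1[C@@H](CO)C(O)c1cc(OC)c(OC)c(OC)c1
A6 | alternative 2 | [(2R,3S)-5-bromo-7-methoxy-2-(3,4,5-trimethoxyphenyl)-2,3-dihydro-1-benzofuran-3-yl]methanol | COc1cc([C@@H]2Oc3c(OC)cc(Br)cc3[C@H]2CO)cc(OC)c1OC
A7 | alternative 3 | 4-bromo-2-{2-[(tert-butyldimethylsilyl)oxy]-1-(4-methylbenzenesulfonyl)ethyl}-6-methoxyphenol | Cc1ccc(cc1)S(=O)(=O)C(CO[Si](C)(C)C(C)(C)C)c1cc(Br)cc(OC)c1O
A8 | alternative 3 | (2R,5R)-2,5-dimethyl-1-[(3,4,5-trimethoxyphenyl)methyl]thiolan-1-ium tetrafluoroborate | C[C@@H]1CC[C@@H](C)[S+]1Cc1cc(OC)c(OC)c(OC)c1.F[B-](F)(F)F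
A9 | alternative 3 | tert-butyl{[(2R,3S)-5-bromo-7-methoxy-2-(3,4,5-trimethoxyphenyl)-2,3-dihydro-1-benzofuran-3-yl]methoxy}dimethylsilane | COc1cc([C@@H]2Oc3c(OC)cc(Br)cc3[C@H]2CO[Si](C)(C)C(C)(C)C)cc(OC)c1OC
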